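## Plan

1. Retrosynthetic cuts, in order: the carboxylic ester; the C8–prenyl bond (dearomative allylation); the C4′=C5′ alkene (Wittig); the pyran ring at O1–C2 and C4–C4a (aryl propargyl ether); the C6–benzoyl bond; the C7–C8 bond of ring A (Claisen); the C4a–C8a bond (acetoacetate dianion acylation); finally the cyclohexene of (S)-limonene.
2. Enabling feature (chromene numbering; ring A = C4a, C5, C6, C7, C8, C8a; side chain C1′–C5′ on C8): the string C4′–C3′–C2′(isopropenyl)–C1′–C8–C8a is the opened ring of limonene with C8a at the acyl level, and C8a, C5 and C7 carry the alternating oxygens of a triketide. Ring A is therefore a masked phloroglucinol that closes by attack of C8 on C7.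
3. Forward order: limonene → acetal acid → 3,5-dioxo ester → ring A → benzoyl on C6 → pyran ring → side-chain enoate → prenyl on C8 (ring A dearomatised) → free acid.
4. Stereochemistry: C2′ is C4 of (S)-limonene and is never alpha to a carbonyl; C8 is set by a chiral palladium catalyst in the prenylation; the E alkene comes from a stabilised ylide.

Key step: step 6

Assumption: the (R,R) enantiomer of the Trost ligand is taken to favour the (8S) epimer in step 14; should the sense be opposite, the (S,S) ligand is used and nothing else changes.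

## Route

Step 1
Reactants: 1 (S)-limonene
Product: 2 (4S)-1-methyl-4-(prop-1-en-2-yl)-7-oxabicyclo[4.1.0]heptane (limonene 1,2-oxide, cis/trans mixture at the epoxide)
Conditions: mCPBA (1.0 equiv), NaHCO3, CH2Cl2, 0 °C
Reagents that add atoms: 3-chloroperoxybenzoic acid (mCPBA), O=C(OO)c1cccc(Cl)c1
Why: Prilezhaev epoxidation, in which the electrophilic peracid should take the trisubstituted ring alkene well ahead of the 1,1-disubstituted isopropenyl group; the epoxide carbons form as a mixture of configurations, which is harmless because both become carbonyl carbons in step 2.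

Step 2
Reactants: 2 (4S)-limonene 1,2-oxide
Product: 4 (3S)-6-oxo-3-(prop-1-en-2-yl)heptanal, via limonene-1,2-diol 3 (not isolated)
Conditions: H5IO6 (1.1 equiv), THF/H2O, 0 to 25 °C
Reagents that add atoms: water, O
Why: acid-promoted epoxide hydrolysis followed in the same flask by Malaprade glycol cleavage, a standard opening of limonene oxide that leaves the isopropenyl group and the stereocentre (now C3) untouched.

Step 3
Reactants: 4 (3S)-6-oxo-3-(prop-1-en-2-yl)heptanal
Product: 5 (5S)-7,7-dimethoxy-5-(prop-1-en-2-yl)heptan-2-one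
Conditions: HC(OMe)3, MeOH, CeCl3·7H2O (cat.), 25 °C
Reagents that add atoms: trimethyl orthoformate, COC(OC)OC; methanol, CO
Why: chemoselective acetalisation, since under lanthanide chloride catalysis in methanol an aldehyde is converted into its dimethyl acetal much faster than a methyl ketone, so the ketone stays free for the degradation in step 4.

Step 4
Reactants: 5 (5S)-7,7-dimethoxy-5-(prop-1-en-2-yl)heptan-2-one
Product: 7 (4S)-6,6-dimethoxy-4-(prop-1-en-2-yl)hexanoic acid, via tribromomethyl ketone 6 (not isolated)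
Conditions: NaOBr (from Br2 and aq. NaOH), 1,4-dioxane/H2O, 0 °C; Na2SO3; then NaH2PO4 to pH 5, 0 °C
Reagents that add atoms: sodium hydroxide, [Na+].[OH-]
Why: haloform reaction, in which the methyl group is brominated exhaustively and hydroxide then expels tribromomethanide; the strongly basic medium keeps bromine as hypobromite ion (a poor electrophile for an isolated alkene) and spares the acetal, and excess oxidant is destroyed with sulfite before the mild acidification.

Step 5
Reactants: 7 (4S)-6,6-dimethoxy-4-(prop-1-en-2-yl)hexanoic acid; 8 methyl acetoacetate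
Product: 11 methyl (8S)-10,10-dimethoxy-3,5-dioxo-8-(prop-1-en-2-yl)decanoate, via acyl imidazolide 9 (not isolated), via dilithio acetoacetate dianion 10 (not isolated)
Conditions: 7, 1,1'-carbonyldiimidazole, THF, 25 °C; added to 10 (3 equiv, from 8 and LiN(iPr)2, 2 equiv per 8, THF, 0 °C) at −78 °C, then 0 °C; aq. NH4Cl
Reagents that add atoms: none
Why: Claisen-type acylation of a beta-keto ester dianion at its terminal (gamma) carbon by an N-acylimidazole, which forms the C8a–C4a bond; the excess dianion takes up the proton of the more acidic product.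

Step 6
Reactants: 11 methyl (8S)-10,10-dimethoxy-3,5-dioxo-8-(prop-1-en-2-yl)decanoate
Product: 14 2-[(2S)-4,4-dimethoxy-2-(prop-1-en-2-yl)butyl]benzene-1,3,5-triol, via trilithium trianion 12 (not isolated), via cyclohexane-1,3,5-trione tautomer 13 (not isolated)
Conditions: LiN(iPr)2 (3.3 equiv), THF, −78 to 25 °C (degassed); aq. NH4Cl, 0 °C
Reagents that add atoms: none
Why: Three equivalents of LiN(iPr)2 should give trianion 12, in which the two internal methylenes (C6 and C4a, chromene numbering) are stabilised enolate carbons and the last equivalent deprotonates the terminal methylene C8; this least stabilised carbanion adds to the ester carbonyl C7, methoxide leaves, and trione 13 (as its lithium salt) tautomerises at once to the aromatic triol 14, which makes the closure irreversible. The closest known reaction type is the base-mediated intramolecular Claisen (Dieckmann-type) cyclisation of 3,5-dioxoalkanoate polyanions to phloroglucinols, the laboratory counterpart of the polyketide Claisen cyclisation and the same enolate-on-ester closure by which 5-oxoalkanoates give cyclohexane-1,3-diones. Ring A closes in a 6-(enolendo)-exo-trig mode by formation of the C7–C8 bond. No stereocentre is formed, and the C2′ centre lies three bonds from the nearest carbonyl and carries no acidic hydrogen, so it cannot epimerise. The selectivity needed is C-acylation at C8 over O-acylation by the enolate oxygen on C8a (which would give a 4-hydroxy-2-pyranone); full deprotonation makes C8 the most nucleophilic site and only C-attack leads to an aromatic product, while the dimethyl acetal and the isopropenyl group are inert to amide base and keep the future enoate carbon C4′ out of reach of the carbanion.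

Step 7
Reactants: 14 2-[(2S)-4,4-dimethoxy-2-(prop-1-en-2-yl)butyl]benzene-1,3,5-triol
Product: 15 2-[(2S)-4,4-dimethoxy-2-(prop-1-en-2-yl)butyl]-1,3,5-tris(methoxymethoxy)benzene
Conditions: MOMCl (4 equiv), iPr2NEt, DMF, 0 to 25 °C
Reagents that add atoms: chloromethyl methyl ether, COCCl
Why: Williamson-type O-alkylation of all three phenols under basic conditions, which provides the directing groups for step 8 and so avoids a Lewis-acid Friedel–Crafts benzoylation that the acetal and the isopropenyl group next to a free phenol would not survive.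

Step 8
Reactants: 15 the tris(methoxymethyl) ether; 16 N-methoxy-N-methylbenzamide
Product: 18 {3-[(2S)-4,4-dimethoxy-2-(prop-1-en-2-yl)butyl]-2,4,6-tris(methoxymethoxy)phenyl}(phenyl)methanone, via aryllithium 17 (not isolated)
Conditions: n-BuLi (1.1 equiv), THF, 0 °C; then 16, −78 to 25 °C; aq. NH4Cl
Reagents that add atoms: none
Why: directed ortho-metalation between two methoxymethoxy groups (the two open ring positions are equivalent by symmetry, so one ketone results) followed by acylation with a Weinreb amide, whose chelated tetrahedral adduct prevents a second addition; this places the benzoyl group on C6.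

Step 9
Reactants: 18 the tris(methoxymethoxy) benzophenone
Product: 19 {3-[(2S)-4,4-dimethoxy-2-(prop-1-en-2-yl)butyl]-2,4,6-trihydroxyphenyl}(phenyl)methanone
Conditions: HCl (1.25 M in MeOH), 25 °C
Reagents that add atoms: none
Why: acid-catalysed transacetalisation of the three aryl methoxymethyl ethers to dimethoxymethane; in anhydrous methanol the side-chain dimethyl acetal only exchanges with the solvent, and dilute acid at room temperature is expected to leave the isopropenyl group alone, as in methoxymethyl removals on lavandulyl-substituted phenols.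

Step 10
Reactants: 19 the trihydroxybenzophenone; 20 3-chloro-3-methylbut-1-yne
Product: 21 {3-[(2S)-4,4-dimethoxy-2-(prop-1-en-2-yl)butyl]-2,6-dihydroxy-4-[(2-methylbut-3-yn-2-yl)oxy]phenyl}(phenyl)methanone
Conditions: 20 (1.5 equiv), K2CO3 (1.2 equiv), KI, CuI (cat.), acetone, 55 °C
Reagents that add atoms: none
Why: copper-catalysed O-propargylation of a phenoxide, selective for the hydroxyl para to the benzoyl group (the oxygen on C8a) because it is the most acidic one and is not hydrogen-bonded to the ketone.

Step 11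
Reactants: 21 the aryl 1,1-dimethylpropargyl ether
Product: 24 {8-[(2S)-4,4-dimethoxy-2-(prop-1-en-2-yl)butyl]-5,7-dihydroxy-2,2-dimethyl-2H-chromen-6-yl}(phenyl)methanone, via allenylphenol 22 (not isolated), via ortho-quinone methide 23 (not isolated)
Conditions: xylenes, 140 °C
Reagents that add atoms: none
Why: aromatic propargyl Claisen rearrangement to the only free ortho position C4a (migration to the substituted C8 is reversible), then 1,5-hydrogen shift and oxa-6π electrocyclisation, so the pyran oxygen is fixed on C8a without a regioisomer.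

Step 12
Reactants: 24 the chromene acetal
Product: 25 (3S)-4-(6-benzoyl-5,7-dihydroxy-2,2-dimethyl-2H-chromen-8-yl)-3-(prop-1-en-2-yl)butanal
Conditions: AcOH/THF/H2O (3:1:1), 35 °C
Reagents that add atoms: water, O
Why: mild acid hydrolysis of an acyclic dimethyl acetal, placed after C6 and C4a are both substituted so that no ring C–H can condense with the aldehyde, and with an acid too weak to protonate the chromene or isopropenyl alkenes.

Step 13
Reactants: 25 the aldehyde; 26 ethyl 2-(triphenylphosphoranylidene)propanoate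
Product: 27 ethyl (2E,5R)-6-(6-benzoyl-5,7-dihydroxy-2,2-dimethyl-2H-chromen-8-yl)-2-methyl-5-(prop-1-en-2-yl)hex-2-enoate
Conditions: 26 (1.5 equiv), toluene, 60 °C
Reagents that add atoms: none
Why: Wittig olefination with an alpha-methyl stabilised ylide, which forms the oxaphosphetane reversibly and should therefore give the E trisubstituted enoate, and which tolerates the chelated phenols (the descriptor at C2′ changes from S to R only through the priority change).

Step 14
Reactants: 27 the aromatic enoate; 28 3-methylbut-2-en-1-yl acetate (prenyl acetate)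
Product: 29 ethyl (2E,5R)-6-[(8S)-6-benzoyl-7-hydroxy-2,2-dimethyl-8-(3-methylbut-2-en-1-yl)-5-oxo-5,8-dihydro-2H-chromen-8-yl]-2-methyl-5-(prop-1-en-2-yl)hex-2-enoate (drawn as the 7-hydroxy-5-oxo tautomer)
Conditions: 28 (1.1 equiv), Pd2(dba)3·CHCl3 (2.5 mol %), (R,R)-DACH-phenyl Trost ligand, N,N'-[(1R,2R)-cyclohexane-1,2-diyl]bis[2-(diphenylphosphanyl)benzamide] (7.5 mol %), Cs2CO3 (1.1 equiv), THF, 0 to 25 °C
Reagents that add atoms: none
Why: Proposed new method: the zerovalent palladium–ligand complex ionises 28 to a cationic 1,1-dimethylallyl palladium complex, and the caesium phenoxide of the acidic acylphloroglucinol 27 attacks its unsubstituted terminus through C8, the ring carbon whose alkylation leaves a stabilised vinylogous acid (O-prenyl ethers can re-ionise under the catalyst, and attack at C6 or C4a would break the benzoyl or chromene conjugation); the chiral pocket of the ligand, not the remote C2′ centre, is relied on to select the face of C8 that gives the (8S) quaternary centre; the closest known reaction types are the racemic Tsuji–Trost dearomative allylation of acylphloroglucinols and the palladium-catalysed asymmetric allylic dearomatisation of naphthols and substituted phenols with this ligand class.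

Step 15
Reactants: 29 the prenylated ethyl ester
Product: 30 (2E,5R)-6-[(8S)-6-benzoyl-7-hydroxy-2,2-dimethyl-8-(3-methylbut-2-en-1-yl)-5-oxo-5,8-dihydro-2H-chromen-8-yl]-2-methyl-5-(prop-1-en-2-yl)hex-2-enoic acid (CNP0333091.1)
Conditions: LiOH·H2O (5 equiv), THF/H2O (3:1), 25 °C; then 1 M HCl to pH 4, 0 °C
Reagents that add atoms: lithium hydroxide, [Li+].[OH-]
Why: ester saponification by acyl–oxygen cleavage; under these conditions the ring A vinylogous acid is present as its delocalised enolate, which protects it from retro-Claisen cleavage and conjugate addition, and neither C8 (quaternary) nor C2′ has an acidic hydrogen.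

## Compound list

1 | (S)-limonene | CC1=CC[C@H](CC1)C(=C)C | starting material
2 | (4S)-1-methyl-4-(prop-1-en-2-yl)-7-oxabicyclo[4.1.0]heptane | CC12OC1C[C@H](CC2)C(=C)C | intermediate
3 | (4S)-1-methyl-4-(prop-1-en-2-yl)cyclohexane-1,2-diol | CC1(O)C(O)C[C@H](CC1)C(=C)C | intermediate (not isolated)
4 | (3S)-6-oxo-3-(prop-1-en-2-yl)heptanal | C=C(C)[C@H](CC=O)CCC(C)=O | intermediate
5 | (5S)-7,7-dimethoxy-5-(prop-1-en-2-yl)heptan-2-one | C=C(C)[C@H](CC(OC)OC)CCC(C)=O | intermediate
6 | (5S)-1,1,1-tribromo-7,7-dimethoxy-5-(prop-1-en-2-yl)heptan-2-one | C=C(C)[C@H](CC(OC)OC)CCC(=O)C(Br)(Br)Br | intermediate (not isolated)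
7 | (4S)-6,6-dimethoxy-4-(prop-1-en-2-yl)hexanoic acid | C=C(C)[C@H](CC(OC)OC)CCC(=O)O | intermediate
8 | methyl acetoacetate | COC(=O)CC(C)=O | starting material
9 | 1-[(4S)-6,6-dimethoxy-4-(prop-1-en-2-yl)hexanoyl]-1H-imidazole | C=C(C)[C@H](CC(OC)OC)CCC(=O)n1ccnc1 | intermediate (not isolated)
10 | dilithium dianion of methyl acetoacetate | [Li+].[Li+].[CH2-]C(=O)[CH-]C(=O)OC | intermediate (not isolated)
11 | methyl (8S)-10,10-dimethoxy-3,5-dioxo-8-(prop-1-en-2-yl)decanoate | C=C(C)[C@H](CC(OC)OC)CCC(=O)CC(=O)CC(=O)OC | intermediate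
12 | trilithium trianion of 11 | [Li+].[Li+].[Li+].C=C(C)[C@H](CC(OC)OC)C[CH-]C(=O)[CH-]C(=O)[CH-]C(=O)OC | intermediate (not isolated)
13 | 2-[(2S)-4,4-dimethoxy-2-(prop-1-en-2-yl)butyl]cyclohexane-1,3,5-trione | C=C(C)[C@H](CC(OC)OC)CC1C(=O)CC(=O)CC1=O | intermediate (not isolated)
14 | 2-[(2S)-4,4-dimethoxy-2-(prop-1-en-2-yl)butyl]benzene-1,3,5-triol | C=C(C)[C@H](CC(OC)OC)Cc1c(O)cc(O)cc1O | intermediate
15 | 2-[(2S)-4,4-dimethoxy-2-(prop-1-en-2-yl)butyl]-1,3,5-tris(methoxymethoxy)benzene | C=C(C)[C@H](CC(OC)OC)Cc1c(OCOC)cc(OCOC)cc1OCOC | intermediate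
16 | N-methoxy-N-methylbenzamide | CON(C)C(=O)c1ccccc1 | starting material
17 | {3-[(2S)-4,4-dimethoxy-2-(prop-1-en-2-yl)butyl]-2,4,6-tris(methoxymethoxy)phenyl}lithium | C=C(C)[C@H](CC(OC)OC)Cc1c(OCOC)c([Li])c(OCOC)cc1OCOC | intermediate (not isolated)
18 | {3-[(2S)-4,4-dimethoxy-2-(prop-1-en-2-yl)butyl]-2,4,6-tris(methoxymethoxy)phenyl}(phenyl)methanone | C=C(C)[C@H](CC(OC)OC)Cc1c(OCOC)c(C(=O)c2ccccc2)c(OCOC)cc1OCOC | intermediate
19 | {3-[(2S)-4,4-dimethoxy-2-(prop-1-en-2-yl)butyl]-2,4,6-trihydroxyphenyl}(phenyl)methanone | C=C(C)[C@H](CC(OC)OC)Cc1c(O)c(C(=O)c2ccccc2)c(O)cc1O | intermediate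
20 | 3-chloro-3-methylbut-1-yne | CC(C)(Cl)C#C | starting material
21 | {3-[(2S)-4,4-dimethoxy-2-(prop-1-en-2-yl)butyl]-2,6-dihydroxy-4-[(2-methylbut-3-yn-2-yl)oxy]phenyl}(phenyl)methanone | C=C(C)[C@H](CC(OC)OC)Cc1c(O)c(C(=O)c2ccccc2)c(O)cc1OC(C)(C)C#C | intermediate
22 | {3-[(2S)-4,4-dimethoxy-2-(prop-1-en-2-yl)butyl]-2,4,6-trihydroxy-5-(3-methylbuta-1,2-dien-1-yl)phenyl}(phenyl)methanone | C=C(C)[C@H](CC(OC)OC)Cc1c(O)c(C(=O)c2ccccc2)c(O)c(C=C=C(C)C)c1O | intermediate (not isolated)
23 | 4-benzoyl-2-[(2S)-4,4-dimethoxy-2-(prop-1-en-2-yl)butyl]-3,5-dihydroxy-6-(3-methylbut-2-en-1-ylidene)cyclohexa-2,4-dien-1-one | C=C(C)[C@H](CC(OC)OC)CC1=C(O)C(C(=O)c2ccccc2)=C(O)C(=CC=C(C)C)C1=O | intermediate (not isolated)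
24 | {8-[(2S)-4,4-dimethoxy-2-(prop-1-en-2-yl)butyl]-5,7-dihydroxy-2,2-dimethyl-2H-chromen-6-yl}(phenyl)methanone | C=C(C)[C@H](CC(OC)OC)Cc1c(O)c(C(=O)c2ccccc2)c(O)c2C=CC(C)(C)Oc12 | intermediate
25 | (3S)-4-(6-benzoyl-5,7-dihydroxy-2,2-dimethyl-2H-chromen-8-yl)-3-(prop-1-en-2-yl)butanal | C=C(C)[C@H](CC=O)Cc1c(O)c(C(=O)c2ccccc2)c(O)c2C=CC(C)(C)Oc12 | intermediate
26 | ethyl 2-(triphenylphosphoranylidene)propanoate | CCOC(=O)C(C)=P(c1ccccc1)(c1ccccc1)c1ccccc1 | starting material
27 | ethyl (2E,5R)-6-(6-benzoyl-5,7-dihydroxy-2,2-dimethyl-2H-chromen-8-yl)-2-methyl-5-(prop-1-en-2-yl)hex-2-enoate | C=C(C)[C@H](C/C=C(\C)C(=O)OCC)Cc1c(O)c(C(=O)c2ccccc2)c(O)c2C=CC(C)(C)Oc12 | intermediate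
28 | 3-methylbut-2-en-1-yl acetate | CC(=O)OCC=C(C)C | starting material
29 | ethyl (2E,5R)-6-[(8S)-6-benzoyl-7-hydroxy-2,2-dimethyl-8-(3-methylbut-2-en-1-yl)-5-oxo-5,8-dihydro-2H-chromen-8-yl]-2-methyl-5-(prop-1-en-2-yl)hex-2-enoate | C=C(C)[C@H](C/C=C(\C)C(=O)OCC)C[C@@]1(CC=C(C)C)C(O)=C(C(=O)c2ccccc2)C(=O)C2=C1OC(C)(C)C=C2 | intermediate
30 | (2E,5R)-6-[(8S)-6-benzoyl-7-hydroxy-2,2-dimethyl-8-(3-methylbut-2-en-1-yl)-5-oxo-5,8-dihydro-2H-chromen-8-yl]-2-methyl-5-(prop-1-en-2-yl)hex-2-enoic acid | C=C(C)[C@H](C/C=C(\C)C(=O)O)C[C@@]1(CC=C(C)C)C(O)=C(C(=O)c2ccccc2)C(=O)C2=C1OC(C)(C)C=C2 | target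

## Step count and risks

Total: 15 steps. Longest linear sequence: 15 steps from (S)-limonene 1; compounds 8, 16, 20, 26 and 28 are purchased.

Step 14 (labelled step, listed first). What may go wrong is insufficient facial discrimination at C8 by the chiral catalyst, possibly mismatched with the C2′ centre, and competing O-prenylation. The fallback uses known chemistry and gives up catalyst control. It sets out from 27, which is C-prenylated with prenyl bromide and NaOMe in methanol at 0 °C (the classical base-mediated dearomative prenylation of acylphloroglucinols). Both C8 epimers form, and the unwanted ethyl (2E,5R)-6-[(8R)-6-benzoyl-7-hydroxy-2,2-dimethyl-8-(3-methylbut-2-en-1-yl)-5-oxo-5,8-dihydro-2H-chromen-8-yl]-2-methyl-5-(prop-1-en-2-yl)hex-2-enoate F1 is removed by chromatography, the two being diastereomers. The route is rejoined at 29.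

Step 6 (key step). What may go wrong is O-acylation by the enolate oxygen on C8a, leading to a 4-hydroxy-2-pyranone, or a trianion whose fully enolised ester is too poor an electrophile, so that it persists and decomposes on warming. The fallback closes ring A through a doubly stabilised carbanion with the benzoyl group already in the chain. It sets out from 7, activated as imidazolide 9 as in step 5, which acylates the dilithio dianion of commercial 1-phenylbutane-1,3-dione to give (8S)-10,10-dimethoxy-1-phenyl-8-(prop-1-en-2-yl)decane-1,3,5-trione F2. The trianion of F2 (LiN(iPr)2, 3 equiv) is carboxylated at its terminal methylene with CO2 to 2-[(2S)-4,4-dimethoxy-2-(prop-1-en-2-yl)butyl]-3,5,7-trioxo-7-phenylheptanoic acid F3. This is methylated at once with trimethylsilyldiazomethane to methyl 2-[(2S)-4,4-dimethoxy-2-(prop-1-en-2-yl)butyl]-3,5,7-trioxo-7-phenylheptanoate F4. KOH in methanol then effects the Claisen cyclisation of the triketo ester (C6 onto C7), the established route from 3,5,7-triketo esters to acylphloroglucinols. The route is rejoined at 19, so steps 7 to 9 are not needed.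

Step 10. What may go wrong is loss of site selectivity among the three phenolic hydroxyls, or sluggish alkylation of the hindered hydroxyl on C8a by the tertiary propargylic electrophile. The fallback builds the pyran ring by a condensation instead of an ether rearrangement. It sets out from 19, which is heated with 3-methylbut-2-enal and ethylenediammonium diacetate (cat.) in xylenes; Knoevenagel condensation at C4a and oxa-6π electrocyclisation give chromene 24 directly, so step 11 is skipped. The price is a regioisomer closed onto the C5 oxygen, {6-[(2S)-4,4-dimethoxy-2-(prop-1-en-2-yl)butyl]-5,7-dihydroxy-2,2-dimethyl-2H-chromen-8-yl}(phenyl)methanone F5, which has to be separated. The route is rejoined at 24.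

## Further compounds

F1 | step 14 | ethyl (2E,5R)-6-[(8R)-6-benzoyl-7-hydroxy-2,2-dimethyl-8-(3-methylbut-2-en-1-yl)-5-oxo-5,8-dihydro-2H-chromen-8-yl]-2-methyl-5-(prop-1-en-2-yl)hex-2-enoate | C=C(C)[C@H](C/C=C(\C)C(=O)OCC)C[C@]1(CC=C(C)C)C(O)=C(C(=O)c2ccccc2)C(=O)C2=C1OC(C)(C)C=C2
F2 | step 6 | (8S)-10,10-dimethoxy-1-phenyl-8-(prop-1-en-2-yl)decane-1,3,5-trione | C=C(C)[C@H](CC(OC)OC)CCC(=O)CC(=O)CC(=O)c1ccccc1
F3 | step 6 | 2-[(2S)-4,4-dimethoxy-2-(prop-1-en-2-yl)butyl]-3,5,7-trioxo-7-phenylheptanoic acid | C=C(C)[C@H](CC(OC)OC)CC(C(=O)O)C(=O)CC(=O)CC(=O)c1ccccc1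
F4 | step 6 | methyl 2-[(2S)-4,4-dimethoxy-2-(prop-1-en-2-yl)butyl]-3,5,7-trioxo-7-phenylheptanoate | C=C(C)[C@H](CC(OC)OC)CC(C(=O)OC)C(=O)CC(=O)CC(=O)c1ccccc1
F5 | step 10 | {6-[(2S)-4,4-dimethoxy-2-(prop-1-en-2-yl)butyl]-5,7-dihydroxy-2,2-dimethyl-2H-chromen-8-yl}(phenyl)methanone | C=C(C)[C@H](CC(OC)OC)Cc1c(O)c(C(=O)c2ccccc2)c2OC(C)(C)C=Cc2c1O
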